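**Strategy**

Ring C is a cyclohex-2-ene-1,4-dione whose C1 ketone, C6 methylene and C5 tertiary carbinol form an aldol (β-hydroxy ketone) triad, the reduced form of a 3,5,5-trisubstituted 2-isoxazoline. The route therefore cuts C1–C6 and C5–O back to a nitrile oxide and a 1,1-disubstituted allylic alcohol. One zinc–tartrate-controlled [3+2] cycloaddition joins the coumarin fragment, as its 3-ylacetohydroximoyl chloride, to 2-prenylallyl alcohol, forges both bonds and sets C5 as R. The isoxazoline then masks the retro-aldol-prone aldol while C3 is added to C4 as a dithiane; N–O cleavage, oxidation at C4 and a C2=C3 Knoevenagel closure complete ring C.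

Key step: step 8

Assumption: the facial sense known for allyl alcohol itself, where the (R,R)-tartrate leads to the (5R)-5-hydroxymethyl-isoxazoline, is taken to hold for the 2-alkylated allylic alcohol; if it proved reversed, the (S,S)-tartrate would be used.

Ring C numbering used below: C1(=O), C2 (bears the coumarin), C3–H, C4(=O), C5(OH)(prenyl), C6H2. The target is 5R.

**Route**

Step 1
Reactants: 1 2-hydroxy-4-methoxybenzaldehyde; 2 succinic anhydride
Product: 3 2-(7-methoxy-2-oxo-2H-chromen-3-yl)acetic acid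
Conditions: disodium succinate (Na2C4H4O4), neat melt, 170 °C
Reagents that add atoms: none
Why: Perkin condensation in which the enolised anhydride adds to the aldehyde, water is lost and the ortho-phenol lactonises onto the nearer carboxyl, a classical entry to coumarin-3-acetic acids that leaves the second carboxyl as the CH2CO2H arm.

Step 2
Reactants: 3 2-(7-methoxy-2-oxo-2H-chromen-3-yl)acetic acid
Product: 4 3-(2-hydroxyethyl)-7-methoxy-2H-chromen-2-one
Conditions: BH3·THF, THF, 0 °C to rt
Reagents that add atoms: none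
Why: Borane reduction of a carboxylic acid, which runs through the acyloxyborane far faster than attack on the conjugated lactone or hydroboration of the electron-poor trisubstituted C3=C4 bond.

Step 3
Reactants: 4 3-(2-hydroxyethyl)-7-methoxy-2H-chromen-2-one
Product: 6 2-(7-methoxy-2-oxo-2H-chromen-3-yl)acetaldehyde oxime (E/Z mixture), via aldehyde 5 (not isolated)
Conditions: DMP, CH2Cl2, 0 °C to rt; then crude aldehyde, NH2OH·HCl, NaOAc, EtOH/H2O, rt
Reagents that add atoms: hydroxylamine hydrochloride, Cl.NO
Why: Dess–Martin oxidation followed by oxime condensation on the crude aldehyde, so that the enolisable arylacetaldehyde-type intermediate is trapped before it can self-condense; both oxime geometries serve in the next step.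

Step 4
Reactants: 6 2-(7-methoxy-2-oxo-2H-chromen-3-yl)acetaldehyde oxime
Product: 7 (Z)-2-(7-methoxy-2-oxo-2H-chromen-3-yl)-N-hydroxyacetimidoyl chloride (the hydroximoyl chloride)
Conditions: NCS, DMF, rt
Reagents that add atoms: N-chlorosuccinimide, ClN1C(=O)CCC1=O
Why: Electrophilic chlorination of the aldoxime carbon by NCS in DMF, the standard preparation of hydroximoyl chlorides, which is faster than chlorination of the lactone-deactivated anisole ring.

Step 5
Reactants: 8 triethyl phosphonoacetate; 9 prenyl bromide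
Product: 10 ethyl 2-(diethoxyphosphoryl)-5-methylhex-4-enoate (racemic)
Conditions: NaH, THF, 0 °C to rt
Reagents that add atoms: none
Why: C-alkylation of the sodium salt of the phosphonoacetate by a primary allylic bromide (SN2), with a slight excess of 8 to hold back dialkylation.

Step 6
Reactants: 10 ethyl 2-(diethoxyphosphoryl)-5-methylhex-4-enoate
Product: 11 ethyl 5-methyl-2-methylidenehex-4-enoate
Conditions: HCHO (37% aq.), K2CO3, THF/H2O, rt to 60 °C
Reagents that add atoms: formaldehyde, C=O
Why: Horner–Wadsworth–Emmons olefination of aqueous formaldehyde by the α-substituted phosphonoacetate, a standard route to 2-alkylacrylates that needs only carbonate as base.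

Step 7
Reactants: 11 ethyl 5-methyl-2-methylidenehex-4-enoate
Product: 12 2-(3-methylbut-2-enyl)prop-2-en-1-ol
Conditions: i-Bu2AlH, CH2Cl2, −78 °C to 0 °C
Reagents that add atoms: none
Why: 1,2-reduction of the enoate by i-Bu2AlH, which delivers allylic alcohols from acrylates without touching isolated alkenes.

Step 8
Reactants: 7 (Z)-2-(7-methoxy-2-oxo-2H-chromen-3-yl)-N-hydroxyacetimidoyl chloride; 12 2-(3-methylbut-2-enyl)prop-2-en-1-ol
Product: 15 3-{[(5R)-5-(hydroxymethyl)-5-(3-methylbut-2-enyl)-4,5-dihydroisoxazol-3-yl]methyl}-7-methoxy-2H-chromen-2-one, via ethylzinc alkoxide 13 (not isolated), via nitrile oxide 14 (not isolated)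
Conditions: Et2Zn (2 equiv in total), diisopropyl (R,R)-tartrate (1 equiv), 1,4-dioxane (additive), CHCl3, 0 °C; 7 added last and slowly
Reagents that add atoms: none
Why: Et2Zn converts 12 into zinc alkoxide 13 and, with the tartrate, assembles a dinuclear zinc tartrate on which the zinc oximate of 7 expels chloride to give nitrile oxide 14 next to the bound alkoxide; a concerted [3+2] cycloaddition then joins the dipole carbon to the terminal =CH2 (C1–C6) and the dipole oxygen to the fully substituted alkene carbon (C5–O). The closest known reaction type is the Et2Zn/tartrate ester-mediated enantioselective nitrile oxide cycloaddition to allylic alcohols, of which a 2-alkylallyl alcohol is a less tested member. The five-membered 2-isoxazoline ring closes in this intermolecular cycloaddition, both ring bonds forming together and suprafacially on the alkene. The one new stereocentre, C5, is set by the (R,R)-tartrate, which ties alkoxide and dipole to neighbouring zinc atoms and leaves one alkene face open, expected to give 5R. The step needs regioselectivity (oxygen to the more substituted carbon, intrinsic for 1,1-disubstituted alkenes), chemoselectivity over the prenyl and coumarin C3=C4 alkenes (both trisubstituted, not zinc-bound and poor dipolarophiles, whereas the free hydroxyl of 12 anchors its alkene to zinc) and suppression of furoxan formation (slow addition of 7 keeps 14 dilute).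

Step 9
Reactants: 15 3-{[(5R)-5-(hydroxymethyl)-5-(3-methylbut-2-enyl)-4,5-dihydroisoxazol-3-yl]methyl}-7-methoxy-2H-chromen-2-one
Product: 16 (5R)-3-[(7-methoxy-2-oxo-2H-chromen-3-yl)methyl]-5-(3-methylbut-2-enyl)-4,5-dihydroisoxazole-5-carbaldehyde
Conditions: DMP, CH2Cl2, 0 °C to rt
Reagents that add atoms: none
Why: Dess–Martin oxidation of the primary alcohol to the aldehyde; C5 is quaternary and cannot epimerise, and the C=N bond, both alkenes and the lactone are inert to the reagent.

Step 10
Reactants: 16 (5R)-3-[(7-methoxy-2-oxo-2H-chromen-3-yl)methyl]-5-(3-methylbut-2-enyl)-4,5-dihydroisoxazole-5-carbaldehyde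
Product: 17 3-{[(5R)-5-[(1,3-dithian-2-yl)(hydroxy)methyl]-5-(3-methylbut-2-enyl)-4,5-dihydroisoxazol-3-yl]methyl}-7-methoxy-2H-chromen-2-one (both carbinol epimers)
Conditions: 1,3-dithiane, n-BuLi, THF, −30 °C; then 16, −78 °C; AcOH quench at −78 °C
Reagents that add atoms: 1,3-dithiane (used as its 2-lithio derivative), C1CSCSC1
Why: Corey–Seebach addition of 2-lithio-1,3-dithiane as formyl anion equivalent, the hindered but highly electrophilic α-oxygenated aldehyde reacting at −78 °C much faster than the lactone carbonyl or the acidic CH2 groups; the new carbinol centre forms without control and is erased at step 12.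

Step 11
Reactants: 17 3-{[(5R)-5-[(1,3-dithian-2-yl)(hydroxy)methyl]-5-(3-methylbut-2-enyl)-4,5-dihydroisoxazol-3-yl]methyl}-7-methoxy-2H-chromen-2-one
Product: 18 3-[(4R)-5-(1,3-dithian-2-yl)-4,5-dihydroxy-4-(3-methylbut-2-enyl)-2-oxopentyl]-7-methoxy-2H-chromen-2-one (both C5' epimers)
Conditions: Mo(CO)6, MeCN/H2O (10:1), 80 °C
Reagents that add atoms: water, O
Why: Reductive N–O cleavage of the 2-isoxazoline by zerovalent molybdenum with hydrolysis of the resulting β-hydroxy imine, a standard unmasking of aldols that involves no enolate, leaves C5 untouched and spares alkenes, the lactone and the unactivated dithiane.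

Step 12
Reactants: 18 3-[(4R)-5-(1,3-dithian-2-yl)-4,5-dihydroxy-4-(3-methylbut-2-enyl)-2-oxopentyl]-7-methoxy-2H-chromen-2-one
Product: 19 3-[(4R)-5-(1,3-dithian-2-yl)-4-hydroxy-4-(3-methylbut-2-enyl)-2,5-dioxopentyl]-7-methoxy-2H-chromen-2-one
Conditions: SO3·pyridine, DMSO, Et3N, CH2Cl2, 0 °C to rt
Reagents that add atoms: none
Why: Parikh–Doering oxidation of the secondary carbinol, chosen because activated DMSO neither cleaves the C4–C5 glycol nor attacks the dithiane sulfur, while the tertiary C5–OH cannot be oxidised; both C4 epimers converge on one ketone.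

Step 13
Reactants: 19 3-[(4R)-5-(1,3-dithian-2-yl)-4-hydroxy-4-(3-methylbut-2-enyl)-2,5-dioxopentyl]-7-methoxy-2H-chromen-2-one
Product: 21 3-[(4R)-4-hydroxy-4-(3-methylbut-2-enyl)-3,6-dioxocyclohex-1-en-1-yl]-7-methoxy-2H-chromen-2-one (target), via ketoaldehyde 20 (not isolated)
Conditions: PhI(OCOCF3)2 (1.2–1.5 equiv), NaHCO3, MeCN/H2O (9:1), 0 °C, short contact; then piperidine (cat.), AcOH (cat.), CH2Cl2, rt
Reagents that add atoms: none
Why: Oxidative dithiane hydrolysis by the trivalent iodine reagent frees the non-enolisable ketoaldehyde, and amine–acid catalysed intramolecular Knoevenagel condensation of the C2 methylene (activated by the C1 ketone and the coumarin) with the aldehyde C3 closes the six-membered ring and dehydrates to C2=C3, C5 being a spectator.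

**Compound list**

1 | 2-hydroxy-4-methoxybenzaldehyde | COc1ccc(C=O)c(O)c1 | starting material
2 | succinic anhydride | O=C1CCC(=O)O1 | starting material
3 | 2-(7-methoxy-2-oxo-2H-chromen-3-yl)acetic acid | OC(=O)Cc1cc2ccc(OC)cc2oc1=O | intermediate
4 | 3-(2-hydroxyethyl)-7-methoxy-2H-chromen-2-one | OCCc1cc2ccc(OC)cc2oc1=O | intermediate
5 | 2-(7-methoxy-2-oxo-2H-chromen-3-yl)acetaldehyde (not isolated) | O=CCc1cc2ccc(OC)cc2oc1=O | intermediate
6 | 2-(7-methoxy-2-oxo-2H-chromen-3-yl)acetaldehyde oxime (E/Z mixture) | ON=CCc1cc2ccc(OC)cc2oc1=O | intermediate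
7 | (Z)-2-(7-methoxy-2-oxo-2H-chromen-3-yl)-N-hydroxyacetimidoyl chloride | O/N=C(\Cl)Cc1cc2ccc(OC)cc2oc1=O | intermediate
8 | triethyl phosphonoacetate | CCOC(=O)CP(=O)(OCC)OCC | starting material
9 | prenyl bromide (1-bromo-3-methylbut-2-ene) | CC(C)=CCBr | starting material
10 | ethyl 2-(diethoxyphosphoryl)-5-methylhex-4-enoate (racemic) | CCOC(=O)C(CC=C(C)C)P(=O)(OCC)OCC | intermediate
11 | ethyl 5-methyl-2-methylidenehex-4-enoate | C=C(CC=C(C)C)C(=O)OCC | intermediate
12 | 2-(3-methylbut-2-enyl)prop-2-en-1-ol | C=C(CO)CC=C(C)C | intermediate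
13 | ethylzinc alkoxide of 12 (not isolated) | CC[Zn]OCC(=C)CC=C(C)C | intermediate
14 | 2-(7-methoxy-2-oxo-2H-chromen-3-yl)acetonitrile oxide (not isolated) | [O-][N+]#CCc1cc2ccc(OC)cc2oc1=O | intermediate
15 | 3-{[(5R)-5-(hydroxymethyl)-5-(3-methylbut-2-enyl)-4,5-dihydroisoxazol-3-yl]methyl}-7-methoxy-2H-chromen-2-one | OC[C@@]1(CC=C(C)C)CC(Cc2cc3ccc(OC)cc3oc2=O)=NO1 | intermediate
16 | (5R)-3-[(7-methoxy-2-oxo-2H-chromen-3-yl)methyl]-5-(3-methylbut-2-enyl)-4,5-dihydroisoxazole-5-carbaldehyde | O=C[C@@]1(CC=C(C)C)CC(Cc2cc3ccc(OC)cc3oc2=O)=NO1 | intermediate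
17 | 3-{[(5R)-5-[(1,3-dithian-2-yl)(hydroxy)methyl]-5-(3-methylbut-2-enyl)-4,5-dihydroisoxazol-3-yl]methyl}-7-methoxy-2H-chromen-2-one (carbinol epimers) | OC(C2SCCCS2)[C@@]1(CC=C(C)C)CC(Cc3cc4ccc(OC)cc4oc3=O)=NO1 | intermediate
18 | 3-[(4R)-5-(1,3-dithian-2-yl)-4,5-dihydroxy-4-(3-methylbut-2-enyl)-2-oxopentyl]-7-methoxy-2H-chromen-2-one (C5' epimers) | OC(C1SCCCS1)[C@@](O)(CC=C(C)C)CC(=O)Cc1cc2ccc(OC)cc2oc1=O | intermediate
19 | 3-[(4R)-5-(1,3-dithian-2-yl)-4-hydroxy-4-(3-methylbut-2-enyl)-2,5-dioxopentyl]-7-methoxy-2H-chromen-2-one | O=C(C1SCCCS1)[C@@](O)(CC=C(C)C)CC(=O)Cc1cc2ccc(OC)cc2oc1=O | intermediate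
20 | 3-[(4R)-4-hydroxy-4-(3-methylbut-2-enyl)-2,5,6-trioxohexyl]-7-methoxy-2H-chromen-2-one (ketoaldehyde, not isolated) | O=CC(=O)[C@@](O)(CC=C(C)C)CC(=O)Cc1cc2ccc(OC)cc2oc1=O | intermediate
21 | 3-[(4R)-4-hydroxy-4-(3-methylbut-2-enyl)-3,6-dioxocyclohex-1-en-1-yl]-7-methoxy-2H-chromen-2-one | COc1ccc2cc(C3=CC(=O)[C@@](O)(CC=C(C)C)CC3=O)c(=O)oc2c1 | target

**Step count and risk**

Total steps: 13. Longest linear sequence: 10 steps (1 → 3 → 4 → 6 → 7 → 15 → 16 → 17 → 18 → 19 → 21; the allylic alcohol branch 8 → 12 joins at step 8).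

Steps most likely to fail:

1. Step 8. The facial selectivity may be poor because the 2-alkyl group crowds the zinc tartrate, and nitrile oxide may be lost to furoxan dimerisation. Fallback (resolution in place of induction), setting out from 7 and 12: slow addition of Et3N to both in CH2Cl2 at rt should give, with the same intrinsic regiochemistry, the racemic isoxazoline alcohol F1. Preparative chromatography on a chiral stationary phase then delivers the 5R enantiomer, and the route is rejoined at 15.

2. Step 11. The dithiane sulfur may bind zerovalent molybdenum and stall N–O cleavage, or C–S bonds may be cut at 80 °C. Fallback (sulfur removed before the reduction), setting out from 17: PhI(OCOCF3)2 in MeOH should exchange the dithiane for a dimethyl acetal, giving the isoxazoline hydroxy dimethyl acetal F2. Mo(CO)6 in MeCN/H2O then opens the ring to the dihydroxy ketone acetal F3. Parikh–Doering oxidation gives the keto acetal F4. Mild aqueous acid (TFA/H2O/CH2Cl2, 0 °C) hydrolyses the acetal to ketoaldehyde 20, where the route is rejoined for the amine-catalysed closure to 21.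

3. Step 13. Excess iodine oxidant may cleave the tertiary α-ketol in glycol fashion, the freed tricarbonyl may close a five-membered aldol onto the C4 ketone, or water may be lost across C5–C6 toward a quinone. Fallback (cyclise one oxidation level lower, oxidise last), setting out from 18: non-oxidative alkylative hydrolysis (MeI, CaCO3, MeCN/H2O, 45 °C) should give the α-hydroxy aldehyde F5. Pyrrolidine/AcOH in CH2Cl2 closes it by Knoevenagel condensation to the 4,5-dihydroxycyclohexenone F6. MnO2 in CH2Cl2 then oxidises the allylic C4 carbinol, rejoining the route at 21.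

**Further compounds**

F1 | step 8 | racemic 3-{[5-(hydroxymethyl)-5-(3-methylbut-2-enyl)-4,5-dihydroisoxazol-3-yl]methyl}-7-methoxy-2H-chromen-2-one | OCC1(CC=C(C)C)CC(Cc2cc3ccc(OC)cc3oc2=O)=NO1
F2 | step 11 | 3-{[(5R)-5-(1-hydroxy-2,2-dimethoxyethyl)-5-(3-methylbut-2-enyl)-4,5-dihydroisoxazol-3-yl]methyl}-7-methoxy-2H-chromen-2-one (carbinol epimers) | COC(OC)C(O)[C@@]1(CC=C(C)C)CC(Cc2cc3ccc(OC)cc3oc2=O)=NO1
F3 | step 11 | 3-[(4R)-4,5-dihydroxy-6,6-dimethoxy-4-(3-methylbut-2-enyl)-2-oxohexyl]-7-methoxy-2H-chromen-2-one (C5' epimers) | COC(OC)C(O)[C@@](O)(CC=C(C)C)CC(=O)Cc1cc2ccc(OC)cc2oc1=O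
F4 | step 11 | 3-[(4R)-4-hydroxy-6,6-dimethoxy-4-(3-methylbut-2-enyl)-2,5-dioxohexyl]-7-methoxy-2H-chromen-2-one | COC(OC)C(=O)[C@@](O)(CC=C(C)C)CC(=O)Cc1cc2ccc(OC)cc2oc1=O
F5 | step 13 | 3-[(4R)-4,5-dihydroxy-4-(3-methylbut-2-enyl)-2,6-dioxohexyl]-7-methoxy-2H-chromen-2-one (C5' epimers) | O=CC(O)[C@@](O)(CC=C(C)C)CC(=O)Cc1cc2ccc(OC)cc2oc1=O
F6 | step 13 | 3-[(4R)-3,4-dihydroxy-4-(3-methylbut-2-enyl)-6-oxocyclohex-1-en-1-yl]-7-methoxy-2H-chromen-2-one (C3 epimers) | COc1ccc2cc(C3=CC(O)[C@@](O)(CC=C(C)C)CC3=O)c(=O)oc2c1
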